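In a one-step world, each part of starting material lost would turn up as target, and choosing a run would mean choosing a conversion. Delta and gamma did not look like that, so before charging anything I needed to know what a lost part was worth and how fast parts were lost.

all flasks: starting material 0.10 M
- delta: reagent 0.25 M; protic impurity 0.010 M; temperature 55 °C; run made earlier
- gamma: reagent 0.25 M; protic impurity 0.040 M; temperature 70 °C; run made earlier
- amber: reagent 0.250 M; protic impurity 0.0200 M; temperature 60 °C; time 2.0 min
- violet: reagent 0.250 M; protic impurity 0.0200 M; temperature 80 °C; time 2.0 min

- delta (time / s: target / %, starting material / %): 10.0: 0.2, 97.7; 12.0: 0, 96.8; 20.0: 1.7, 95.0; 25.0: 1.5, 93.6; 40.0: 2.8, 89.4; 60.0: 5.1, 84.5; 90.0: 8.7, 79.5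
- gamma (time / s: target / %, starting material / %): 10.0: 3.5, 88.8; 20.0: 7.4, 79.7; 25.0: 9.5, 75.9; 40.0: 13.1, 64.0; 50.0: 16.2, 57.8; 60.0: 18.9, 52.5

(scatter of a reading: 0.5 percentage points)

1. which of the two there is more of at the end, amber (isomer of the product / target)
2. which of the two there is more of at the end, violet (isomer of the product / target)
3. how much target is there at the end, in percent of the starting material charged: amber
4. how much target is there at the end, in percent of the starting material charged: violet

- a reading or a percentage of target counts all its forms, free or not

My choice lay between amber and violet: same charge, same time, different temperature. I had to say whether the heat repaid itself, so I replaced the curves by means. Target over starting material lost was 0.424 at delta's last reading and 0.398 at gamma's. I kept their mean, 0.411, as the target share, an overall selectivity. It is a late value: gamma's first reading gave 0.313, less than that.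

For the loss I took a mean first-order constant, minus the ln of the fraction left over the time: 0.00255 s⁻¹ in delta and 0.0107 s⁻¹ in gamma. To check the error of that mean, delta's constant leaves 90.3% at 40.0 s, against 89.4% read. Gamma was hotter and also richer in protic impurity, so their ratio carries both. Spreading ln k evenly over the temperature gap, and carrying it on past gamma for violet, gave an estimate of 0.00412 s⁻¹ for amber and 0.0280 s⁻¹ for violet. On that estimate amber would keep 61.0% of its starting material and violet 3.47%. The share turned those into 16.0% and 39.7% of target. Violet promised 2.48 times amber's target, so I chose violet. The isomer of the product was not among the columns read, so I made no reckoning of it.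

The forecast gave 17% for amber and 55% for violet, with isomer of the product ahead in amber and target ahead in violet, holding that “target seems to build late”. I had held the share flat, so we parted on violet.

Amber ended at 16.3% of target and violet at 46.4%, idle adduct counted in, with isomer of the product at 9.87% and 14.3%.

    starting material + protic impurity → quenched substrate (k = 0.0436 M⁻¹ s⁻¹, Ea = 72.0 kJ mol⁻¹)
    reagent + target ⇌ idle adduct, settled at all times (K = 1.70 M⁻¹, ΔH = −25.0 kJ mol⁻¹)
    intermediate ⇌ isomer of the product (K = 2.65, k = 0.0255 s⁻¹, Ea = 100 kJ mol⁻¹, ΔH = −45.0 kJ mol⁻¹)
    intermediate ⇌ target (K = 2.61, k = 0.0502 s⁻¹, Ea = 91.0 kJ mol⁻¹, ΔH = 6.00 kJ mol⁻¹)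
    starting material + reagent → intermediate + by-product (k = 0.0152 M⁻¹ s⁻¹, Ea = 78.0 kJ mol⁻¹)
    (constants at 60 °C)

Violet had 13.5% of its starting material left, so its share was 0.536, above the carried 0.411, while amber's was 0.413. Amber left until 5.0 min kept 32.3% of its starting material, so the carried share made 27.8% of target, and that flask held 28.2%.

The readings were computed for substances that don't exist.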